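0.0313 /h was the number I took from the maple flask: the visible turnover rate, which is the target gained up to 12.0 h divided by the area under the dissolved substrate curve up to then. It is a reading of the target that stays, not the constant of any one step, taken with c(partner) above c(solid substrate).

| setting | maple | flask |
|---|---|---|
| solid substrate | 0.13 M | 0.13 M |
| partner | 0.234 M | 0.234 M |
| protic impurity | 0.13 M | 0.130 M |
| remark | the very flask that is asked about, followed so far |  |
| time |  | 30 h |

- maple (time / h: target / %, dissolved substrate / %): 1.50: 0, 4.9; 4.00: 1.1, 9.4; 8.00: 2.4, 15.1; 12.0: 4.3, 18.4

(scatter of a reading: 0.5 percentage points)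

- as a solid, counted per litre of solution: solid substrate
- at the start none of the solid substrate is in solution
- dissolved substrate means what is dissolved; the solid is not counted in it

* target at 30 h, in percent of the solid substrate charged
* concentration of dissolved substrate in solution at 30 h, in percent of saturation

Over 30 h that rate counted 0.939 turnovers. I held dissolved substrate at its last reading, 18.4%, from 12.0 h on, which gave me 14.7% target. The forecast said 15.5% (11.5% to 21%) and 72% of saturation (55% to 88%), reasoning that “solid stays in excess”. The flask gave 9.01% target and 17.9% of saturation.

    solid substrate ⇌ dissolved substrate, rate k1*(cs1 - [dissolved substrate]) while solid is left; crystals form when [dissolved substrate] > cs1 (solubility = 0.0550 M, k = 2.30 × 10⁻⁵ /s)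
    dissolved substrate + partner → target (k = 1.10 × 10⁻⁴ /M/s)
    dissolved substrate + target → side product (k = 1.50 × 10⁻⁴ /M/s)
    target ⇌ isomer of the product (K = 2.80, k = 1.90 × 10⁻⁴ /s)
    solid substrate + protic impurity → quenched substrate (k = 3.00 × 10⁻⁴ /M/s)

My held level was wrong: at the asked time this flask had 0% solid substrate and 7.57% dissolved substrate. With c(partner) as charged, the step to target has a pseudo-first-order constant of 0.0927 /h, and my 0.0313 /h is a third of that. Without the step to isomer of the product, target at the asked time stood at 28.5% instead of 9.01%, the largest single effect, though it covered 21% of the shortfall from the full charge.

Scaled in proportion to the 0.059 M of partner in the neighbour flask, my rate counted 0.236 turnovers, and with its final 26.4% dissolved substrate held throughout, that gave 6.25% target. The computed flask gave 3.55%, having started with no dissolved substrate.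

(All runs are calculated for substances that don't exist; noise was put on by code.)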